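**Plan**

- Cuts, in retrosynthetic order: the O–tBu bond on the 4′-oxygen; C1′–C2′ of ring B (quinone back to a 4-alkynyl-4-hydroxycyclobutenone); the alkyne–carbinol bond (acetylide plus 3-tert-butoxy-4-prenylcyclobutenedione); the C3–alkyne carbon back to a chroman-3-ylmethanol; O1–C2 of the pyran ring and the malonate-derived C3 unit; the aryl–prenyl and aryl–CHO bonds of ring A.
- Enabling feature: ring B is a 2-hydroxy-1,4-benzoquinone with the chroman on C1′, C2′=O, prenyl on C3′, oxygen on C4′, C5′=O and a lone H on C6′. The four squarate carbons map onto C2′–C5′ and the two alkyne carbons onto C6′ and C1′.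
- Forward: ring A (3,5-dimethoxyphenol) is prenylated and formylated; a coumarin is built and reduced to a prochiral triol; the pyran ring closes by Mitsunobu etherification; the C3 arm is homologated to the alkyne and joined to the squarate piece; ring B closes last by thermal ring expansion; the tert-butyl group is then removed.
- Stereochemistry: the only stereocentre, C3, comes from lipase desymmetrisation of the triacetate of the prochiral triol. No bond to C3 is made or broken afterwards, so the (S)-monoacetate leads to the (3R) target.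

Key step: step 15

Assumption: the lipase treats the arylmethyl group as the large substituent, as with 2-benzylpropane-1,3-diol diacetates, so that hydrolysis leaves the (S)-monoacetate; the sense is to be confirmed at alcohol 15 before material is carried on.

(prenyl = 3-methylbut-2-en-1-yl)

**Route**

Step 1
Reactants: 1 3,5-dimethoxyphenol
Product: 2 (3,5-dimethoxyphenoxy)triisopropylsilane
Conditions: TIPSCl, imidazole, DMF, rt
Reagents that add atoms: chlorotriisopropylsilane, CC(C)[Si](Cl)(C(C)C)C(C)C
Why: Routine silylation of a phenol; the bulky, weakly coordinating OTIPS group is chosen to shield C2/C6 and leave the two methoxy groups as the only effective directors for the metalation in step 2.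

Step 2
Reactants: 2 (3,5-dimethoxyphenoxy)triisopropylsilane; 3 prenyl bromide
Product: 6 3,5-dimethoxy-4-(3-methylbut-2-en-1-yl)phenol, via C4-aryllithium 4 (not isolated), via prenylated silyl ether 5 (not isolated)
Conditions: n-BuLi, THF, 0 °C → rt; CuBr·SMe2 (10 mol %), 3, −78 °C → rt; then TBAF, rt; aq. NH4Cl
Reagents that add atoms: none
Why: Directed ortho-metalation at C4 between the two methoxy groups, copper-assisted SN2 allylation by prenyl bromide at its unsubstituted terminus and fluoride desilylation in the same flask should give a mirror-symmetric phenol whose two positions ortho to OH are equivalent.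

Step 3
Reactants: 6 3,5-dimethoxy-4-(3-methylbut-2-en-1-yl)phenol
Product: 7 6-hydroxy-2,4-dimethoxy-3-(3-methylbut-2-en-1-yl)benzaldehyde
Conditions: MgCl2, Et3N, (CH2O)n, MeCN, reflux; cold dilute HCl work-up
Reagents that add atoms: paraformaldehyde (formaldehyde), C=O
Why: Magnesium-phenoxide-directed ortho-formylation (hydroxymethylation, then hydride transfer to a second formaldehyde) is specific for the position ortho to OH, and because C2 and C6 of 6 are equivalent only one aldehyde can form; the isolated trisubstituted alkene is inert.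

Step 4
Reactants: 7 6-hydroxy-2,4-dimethoxy-3-(3-methylbut-2-en-1-yl)benzaldehyde; 8 diethyl malonate
Product: 9 ethyl 5,7-dimethoxy-6-(3-methylbut-2-en-1-yl)-2-oxo-2H-chromene-3-carboxylate
Conditions: piperidine (cat.), AcOH (cat.), EtOH, reflux
Reagents that add atoms: none
Why: Knoevenagel condensation followed by lactonisation of the phenol onto the cis ester gives the coumarin-3-carboxylate, which installs the three-carbon unit (future C2, C3 and the exocyclic carbon) and masks the phenol.

Step 5
Reactants: 9 ethyl 5,7-dimethoxy-6-(3-methylbut-2-en-1-yl)-2-oxo-2H-chromene-3-carboxylate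
Product: 11 2-{[6-hydroxy-2,4-dimethoxy-3-(3-methylbut-2-en-1-yl)phenyl]methyl}propane-1,3-diol, via dihydrocoumarin ester 10 (not isolated)
Conditions: NaBH4, THF/EtOH, 0 °C; then LiBH4, 0 °C → rt; aq. NH4Cl
Reagents that add atoms: none
Why: Borohydride adds 1,4 to the doubly activated C3=C4 bond (conjugate reduction of an alkylidene-malonate-type acceptor) and LiBH4 then reduces the aryl lactone and the ethyl ester to the prochiral triol; the prenyl alkene is not touched by hydride.

Step 6
Reactants: 11 2-{[6-hydroxy-2,4-dimethoxy-3-(3-methylbut-2-en-1-yl)phenyl]methyl}propane-1,3-diol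
Product: 12 2-{[6-(acetyloxy)-2,4-dimethoxy-3-(3-methylbut-2-en-1-yl)phenyl]methyl}propane-1,3-diyl diacetate
Conditions: Ac2O, pyridine, DMAP (cat.), CH2Cl2, rt
Reagents that add atoms: acetic anhydride, CC(=O)OC(C)=O
Why: Exhaustive DMAP-catalysed acetylation turns the triol into the prochiral ester needed for hydrolytic desymmetrisation.

Step 7
Reactants: 12 2-{[6-(acetyloxy)-2,4-dimethoxy-3-(3-methylbut-2-en-1-yl)phenyl]methyl}propane-1,3-diyl diacetate
Product: 13 (2S)-3-hydroxy-2-{[6-hydroxy-2,4-dimethoxy-3-(3-methylbut-2-en-1-yl)phenyl]methyl}propyl acetate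
Conditions: Burkholderia cepacia lipase (Amano PS), 0.1 M phosphate buffer pH 7/acetone 9:1, 25 °C
Reagents that add atoms: none
Why: Enzymatic desymmetrisation by enantiotopic-group-selective ester hydrolysis: the lipase should cleave the labile aryl acetate and the one primary acetate whose alcohol it would acylate (arylmethyl as the large group), which sets the only stereocentre as (S), and any over-hydrolysis to the triol removes mainly the minor enantiomer.

Step 8
Reactants: 13 (2S)-3-hydroxy-2-{[6-hydroxy-2,4-dimethoxy-3-(3-methylbut-2-en-1-yl)phenyl]methyl}propyl acetate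
Product: 14 [(3S)-5,7-dimethoxy-6-(3-methylbut-2-en-1-yl)-3,4-dihydro-2H-chromen-3-yl]methyl acetate
Conditions: PPh3, DIAD, THF, 0 °C → rt
Reagents that add atoms: none
Why: Intramolecular Mitsunobu etherification, in which the phenol (the only acidic pronucleophile) displaces the phosphonium-activated primary hydroxyl in a 6-exo-tet closure of the pyran ring; the stereocentre is not a reacting centre, so its configuration is carried over and the descriptor becomes 3S only through the CIP priorities.

Step 9
Reactants: 14 [(3S)-5,7-dimethoxy-6-(3-methylbut-2-en-1-yl)-3,4-dihydro-2H-chromen-3-yl]methyl acetate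
Product: 15 [(3R)-5,7-dimethoxy-6-(3-methylbut-2-en-1-yl)-3,4-dihydro-2H-chromen-3-yl]methanol
Conditions: K2CO3 (cat.), MeOH, 0 °C → rt
Reagents that add atoms: none
Why: Base-catalysed transesterification (Zemplén-type methanolysis) removes the primary acetate without affecting the aryl ethers, the alkene or the stereocentre.

Step 10
Reactants: 15 [(3R)-5,7-dimethoxy-6-(3-methylbut-2-en-1-yl)-3,4-dihydro-2H-chromen-3-yl]methanol
Product: 16 (3S)-5,7-dimethoxy-6-(3-methylbut-2-en-1-yl)-3,4-dihydro-2H-chromene-3-carbaldehyde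
Conditions: Dess–Martin periodinane, NaHCO3, CH2Cl2, 0 °C; used crude at once
Reagents that add atoms: none
Why: Dess–Martin oxidation under buffered, non-basic conditions stops at the aldehyde and is chosen to avoid enolisation or retro-oxa-Michael opening of this α-stereogenic β-aryloxy aldehyde.

Step 11
Reactants: 16 (3S)-5,7-dimethoxy-6-(3-methylbut-2-en-1-yl)-3,4-dihydro-2H-chromene-3-carbaldehyde
Product: 17 (3R)-3-(2,2-dibromoethenyl)-5,7-dimethoxy-6-(3-methylbut-2-en-1-yl)-3,4-dihydro-2H-chromene
Conditions: PPh3, CBr4, CH2Cl2, 0 °C (ylide preformed), then 16, 0 °C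
Reagents that add atoms: carbon tetrabromide, BrC(Br)(Br)Br
Why: Ramirez dibromo-olefination (first stage of the Corey–Fuchs sequence) is a salt-free, essentially neutral Wittig reaction that should convert the aldehyde into the 1,1-dibromoalkene without epimerising the adjacent centre.

Step 12
Reactants: 18 di-tert-butyl squarate (3,4-di-tert-butoxycyclobut-3-ene-1,2-dione)
Product: 20 3-tert-butoxy-4-(prop-2-en-1-yl)cyclobut-3-ene-1,2-dione, via magnesium alkoxide adduct 19 (not isolated)
Conditions: allylMgBr, THF, −78 °C; TFAA, −78 → 0 °C; aq. NaHCO3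
Reagents that add atoms: allylmagnesium bromide, C=CC[Mg]Br
Why: 1,2-Addition of the Grignard reagent to a squarate carbonyl, trifluoroacetylation of the alkoxide, ionisation and loss of one tert-butyl group from the alkoxy-stabilised cation (the standard squarate to 3-alkyl-4-alkoxycyclobutenedione transposition) should give the dione; allyl is used because prenyl organometallics would deliver the reverse-prenyl isomer by γ-attack.

Step 13
Reactants: 20 3-tert-butoxy-4-(prop-2-en-1-yl)cyclobut-3-ene-1,2-dione
Product: 21 3-tert-butoxy-4-(3-methylbut-2-en-1-yl)cyclobut-3-ene-1,2-dione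
Conditions: 2-methylbut-2-ene (excess), Hoveyda–Grubbs II catalyst (3 mol %), CH2Cl2, 35 °C
Reagents that add atoms: 2-methylbut-2-ene, CC=C(C)C
Why: Olefin cross-metathesis of the terminal allyl group with excess 2-methylbut-2-ene converts allyl into prenyl with loss of propene, while the tetrasubstituted, electron-poor ring alkene is inert to the ruthenium carbene.

Step 14
Reactants: 17 (3R)-3-(2,2-dibromoethenyl)-5,7-dimethoxy-6-(3-methylbut-2-en-1-yl)-3,4-dihydro-2H-chromene; 21 3-tert-butoxy-4-(3-methylbut-2-en-1-yl)cyclobut-3-ene-1,2-dione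
Product: 23 3-tert-butoxy-4-{[(3R)-5,7-dimethoxy-6-(3-methylbut-2-en-1-yl)-3,4-dihydro-2H-chromen-3-yl]ethynyl}-4-hydroxy-2-(3-methylbut-2-en-1-yl)cyclobut-2-en-1-one (both carbinol epimers), via lithium acetylide 22 (not isolated)
Conditions: 17, n-BuLi (2.0 equiv), THF, −78 → −20 °C; recool and cannulate into 21 (1.2 equiv), THF, −78 °C; aq. NH4Cl at −78 °C; Et3N-deactivated silica
Reagents that add atoms: none
Why: The second stage of the Corey–Fuchs sequence (Br–Li exchange, α-elimination with 1,2-shift, deprotonation) gives the lithium acetylide, which should add 1,2 to the more electrophilic carbonyl of 21, the one next to C–OtBu and not in vinylogous-ester conjugation with the alkoxy group; the new carbinol centre is of no consequence and C3 is untouched.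

Step 15
Reactants: 23 3-tert-butoxy-4-{[(3R)-5,7-dimethoxy-6-(3-methylbut-2-en-1-yl)-3,4-dihydro-2H-chromen-3-yl]ethynyl}-4-hydroxy-2-(3-methylbut-2-en-1-yl)cyclobut-2-en-1-one
Product: 24 2-tert-butoxy-5-[(3R)-5,7-dimethoxy-6-(3-methylbut-2-en-1-yl)-3,4-dihydro-2H-chromen-3-yl]-3-(3-methylbut-2-en-1-yl)cyclohexa-2,5-diene-1,4-dione
Conditions: MeCN (0.01 M, degassed), 80 °C
Reagents that add atoms: none
Why: Heating opens the cyclobutenone by conrotatory 4π-electrocyclic cleavage of the C1–C4 bond, the hydroxyl rotating outward so that the alkynyl group lies cis to the new ketene; the ketene carbon then bonds to the distal alkyne carbon to give a six-membered diradical (ring σ-radical at C6′ and an oxygen-delocalised radical), and transfer of the hydroxyl hydrogen to C6′ gives the quinone. The closest known reaction is the thermal rearrangement of 4-alkynyl-4-hydroxycyclobutenones to 1,4-benzoquinones (Moore rearrangement). Ring B closes in a 6-endo-dig mode with respect to the alkyne, forming C1′–C2′. No stereocentre is created: the carbinol carbon becomes C5′=O, so both epimers of 23 converge, and C3 only carries the side chain (its C–H is not within 1,5-reach of the C6′ radical). The selectivity needed is six- over five-membered closure (quinone versus alkylidenecyclopentenedione), which the secondary-alkyl substituent on the alkyne should secure because it gives no stabilisation to the exocyclic vinyl radical of the 5-exo path, while the free OH supplies the hydrogen quickly. The substituent pattern is already fixed by step 14, so prenyl ends up between C2′=O and C4′–OtBu and the chroman on C1′.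

Step 16
Reactants: 24 2-tert-butoxy-5-[(3R)-5,7-dimethoxy-6-(3-methylbut-2-en-1-yl)-3,4-dihydro-2H-chromen-3-yl]-3-(3-methylbut-2-en-1-yl)cyclohexa-2,5-diene-1,4-dione
Product: 25 2-hydroxy-5-[(3R)-5,7-dimethoxy-6-(3-methylbut-2-en-1-yl)-3,4-dihydro-2H-chromen-3-yl]-3-(3-methylbut-2-en-1-yl)cyclohexa-2,5-diene-1,4-dione (CNP0241224.1)
Conditions: TFA (10 equiv), 1,3,5-trimethoxybenzene (3 equiv), CH2Cl2, 0 °C, short contact; pH 7 buffer quench
Reagents that add atoms: none
Why: Acidolysis of the tert-butyl vinylogous ester (carbonyl protonation and E1 loss of 2-methylpropene) should unveil the 2-hydroxyquinone while leaving the aryl methyl ethers intact; low temperature, short contact and an arene scavenger for the tert-butyl cation are used to protect the two prenyl groups and C8 of ring A.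

**Compound list**

1 | 3,5-dimethoxyphenol | COc1cc(O)cc(OC)c1 | starting material
2 | (3,5-dimethoxyphenoxy)triisopropylsilane | COc1cc(O[Si](C(C)C)(C(C)C)C(C)C)cc(OC)c1 | intermediate
3 | prenyl bromide (1-bromo-3-methylbut-2-ene) | CC(C)=CCBr | starting material
4 | [2,6-dimethoxy-4-(triisopropylsilyloxy)phenyl]lithium | [Li]c1c(OC)cc(O[Si](C(C)C)(C(C)C)C(C)C)cc1OC | intermediate (not isolated)
5 | [3,5-dimethoxy-4-(3-methylbut-2-en-1-yl)phenoxy]triisopropylsilane | COc1cc(O[Si](C(C)C)(C(C)C)C(C)C)cc(OC)c1CC=C(C)C | intermediate (not isolated)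
6 | 3,5-dimethoxy-4-(3-methylbut-2-en-1-yl)phenol | COc1cc(O)cc(OC)c1CC=C(C)C | intermediate
7 | 6-hydroxy-2,4-dimethoxy-3-(3-methylbut-2-en-1-yl)benzaldehyde | COc1cc(O)c(C=O)c(OC)c1CC=C(C)C | intermediate
8 | diethyl malonate | CCOC(=O)CC(=O)OCC | starting material
9 | ethyl 5,7-dimethoxy-6-(3-methylbut-2-en-1-yl)-2-oxo-2H-chromene-3-carboxylate | CCOC(=O)C1=Cc2c(OC)c(CC=C(C)C)c(OC)cc2OC1=O | intermediate
10 | ethyl 5,7-dimethoxy-6-(3-methylbut-2-en-1-yl)-2-oxo-3,4-dihydro-2H-chromene-3-carboxylate (racemic) | CCOC(=O)C1Cc2c(OC)c(CC=C(C)C)c(OC)cc2OC1=O | intermediate (not isolated)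
11 | 2-{[6-hydroxy-2,4-dimethoxy-3-(3-methylbut-2-en-1-yl)phenyl]methyl}propane-1,3-diol | OCC(CO)Cc1c(O)cc(OC)c(CC=C(C)C)c1OC | intermediate
12 | 2-{[6-(acetyloxy)-2,4-dimethoxy-3-(3-methylbut-2-en-1-yl)phenyl]methyl}propane-1,3-diyl diacetate | CC(=O)OCC(COC(C)=O)Cc1c(OC(C)=O)cc(OC)c(CC=C(C)C)c1OC | intermediate
13 | (2S)-3-hydroxy-2-{[6-hydroxy-2,4-dimethoxy-3-(3-methylbut-2-en-1-yl)phenyl]methyl}propyl acetate | COc1cc(O)c(C[C@H](COC(C)=O)CO)c(OC)c1CC=C(C)C | intermediate
14 | [(3S)-5,7-dimethoxy-6-(3-methylbut-2-en-1-yl)-3,4-dihydro-2H-chromen-3-yl]methyl acetate | COc1cc2c(c(OC)c1CC=C(C)C)C[C@H](COC(C)=O)CO2 | intermediate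
15 | [(3R)-5,7-dimethoxy-6-(3-methylbut-2-en-1-yl)-3,4-dihydro-2H-chromen-3-yl]methanol | COc1cc2c(c(OC)c1CC=C(C)C)C[C@H](CO)CO2 | intermediate
16 | (3S)-5,7-dimethoxy-6-(3-methylbut-2-en-1-yl)-3,4-dihydro-2H-chromene-3-carbaldehyde | COc1cc2c(c(OC)c1CC=C(C)C)C[C@H](C=O)CO2 | intermediate
17 | (3R)-3-(2,2-dibromoethenyl)-5,7-dimethoxy-6-(3-methylbut-2-en-1-yl)-3,4-dihydro-2H-chromene | COc1cc2c(c(OC)c1CC=C(C)C)C[C@H](C=C(Br)Br)CO2 | intermediate
18 | di-tert-butyl squarate (3,4-di-tert-butoxycyclobut-3-ene-1,2-dione) | CC(C)(C)OC1=C(OC(C)(C)C)C(=O)C1=O | starting material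
19 | bromomagnesium alkoxide of 4-allyl-2,3-di-tert-butoxy-4-hydroxycyclobut-2-en-1-one | C=CCC1(O[Mg]Br)C(OC(C)(C)C)=C(OC(C)(C)C)C1=O | intermediate (not isolated)
20 | 3-tert-butoxy-4-(prop-2-en-1-yl)cyclobut-3-ene-1,2-dione | C=CCC1=C(OC(C)(C)C)C(=O)C1=O | intermediate
21 | 3-tert-butoxy-4-(3-methylbut-2-en-1-yl)cyclobut-3-ene-1,2-dione | CC(C)=CCC1=C(OC(C)(C)C)C(=O)C1=O | intermediate
22 | lithium acetylide of (3R)-3-ethynyl-5,7-dimethoxy-6-(3-methylbut-2-en-1-yl)-3,4-dihydro-2H-chromene | COc1cc2c(c(OC)c1CC=C(C)C)C[C@H](C#C[Li])CO2 | intermediate (not isolated)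
23 | 3-tert-butoxy-4-{[(3R)-5,7-dimethoxy-6-(3-methylbut-2-en-1-yl)-3,4-dihydro-2H-chromen-3-yl]ethynyl}-4-hydroxy-2-(3-methylbut-2-en-1-yl)cyclobut-2-en-1-one (carbinol epimers) | COc1cc2c(c(OC)c1CC=C(C)C)C[C@H](C#CC1(O)C(OC(C)(C)C)=C(CC=C(C)C)C1=O)CO2 | intermediate
24 | 2-tert-butoxy-5-[(3R)-5,7-dimethoxy-6-(3-methylbut-2-en-1-yl)-3,4-dihydro-2H-chromen-3-yl]-3-(3-methylbut-2-en-1-yl)cyclohexa-2,5-diene-1,4-dione | COc1cc2c(c(OC)c1CC=C(C)C)C[C@H](C1=CC(=O)C(OC(C)(C)C)=C(CC=C(C)C)C1=O)CO2 | intermediate
25 | 2-hydroxy-5-[(3R)-5,7-dimethoxy-6-(3-methylbut-2-en-1-yl)-3,4-dihydro-2H-chromen-3-yl]-3-(3-methylbut-2-en-1-yl)cyclohexa-2,5-diene-1,4-dione | COc1cc2c(c(OC)c1CC=C(C)C)C[C@H](C1=CC(=O)C(O)=C(CC=C(C)C)C1=O)CO2 | target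

**Step count**

Total: 16 steps. Longest linear sequence: 14 steps (steps 1–11 and 14–16, from 3,5-dimethoxyphenol); the squarate branch is 2 steps (12–13).

**Steps most likely to fail**

Step 7 (lipase desymmetrisation). The enzyme may discriminate poorly, or in the opposite sense, between the enantiotopic acetates of this 2,6-disubstituted benzyl substrate, and 1,3-acyl migration in the monoacetate may erode the enantiomeric purity. The fallback sets out from triol 11 and comes back at alcohol 15. Direct intramolecular Mitsunobu cyclisation of 11 (PPh3, DIAD, THF) would give the racemic chroman-3-ylmethanol F1. Esterification with (S)-2-methoxy-2-phenylacetic acid (EDC, DMAP, CH2Cl2, 0 °C) and separation of the two diastereomers by chromatography or crystallisation would give the ester of the (R)-alcohol, the (2S)-2-methoxy-2-phenylacetate F2. Its methanolysis (K2CO3, MeOH) returns 15. This resolution gives up half of the material but its outcome can be assigned from the mandelate and does not depend on the enzyme.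

Step 15 (ring expansion). The ketene may close onto the proximal alkyne carbon (five-membered closure to an alkylidenecyclopentenedione), the diradical may abstract hydrogen from solvent or side chains, or the tert-butyl group may be lost thermally before ring expansion. The fallback sets out from aldehyde 16 (with dione 21) and comes back at quinone 24. Takai iodo-olefination of 16 (CrCl2, CHI3, THF, 0 °C) would give the (E)-vinyl iodide F3. Iodine–lithium exchange (t-BuLi, Et2O, −78 °C) and addition to 21 would give the 4-alkenyl-4-hydroxycyclobutenone F4. On heating (toluene, 110 °C) this opens to a dienylketene that can close only by 6π-electrocyclisation, forming the same C1′–C2′ bond, and tautomerises to the hydroquinone F5. Oxidation (Ag2O, Et2O) then gives 24.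

Step 16 (tert-butyl cleavage). The acid may protonate the prenyl alkenes (cyclisation of the 3′-prenyl group onto the freed 4′-OH to a pyranoquinone, or Markovnikov addition), and the tert-butyl cation may alkylate ring A at C8. The fallback sets out from 24 and comes back at 25. Trans-silylation with TMSOTf and 2,6-lutidine (CH2Cl2, −20 °C), in which the base removes the tert-butyl group as 2-methylpropene and no free Brønsted acid is present, would give the trimethylsilyl vinylogous ester F6. This is hydrolysed to 25 on work-up with pH 7 buffer.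

**Further compounds**

F1 | step 7 | racemic [5,7-dimethoxy-6-(3-methylbut-2-en-1-yl)-3,4-dihydro-2H-chromen-3-yl]methanol | COc1cc2c(c(OC)c1CC=C(C)C)CC(CO)CO2
F2 | step 7 | [(3S)-5,7-dimethoxy-6-(3-methylbut-2-en-1-yl)-3,4-dihydro-2H-chromen-3-yl]methyl (2S)-2-methoxy-2-phenylacetate (ester of 15) | COc1cc2c(c(OC)c1CC=C(C)C)C[C@H](COC(=O)[C@@H](OC)c1ccccc1)CO2
F3 | step 15 | (3R)-3-[(E)-2-iodoethenyl]-5,7-dimethoxy-6-(3-methylbut-2-en-1-yl)-3,4-dihydro-2H-chromene | COc1cc2c(c(OC)c1CC=C(C)C)C[C@H](/C=C/I)CO2
F4 | step 15 | 3-tert-butoxy-4-{(E)-2-[(3R)-5,7-dimethoxy-6-(3-methylbut-2-en-1-yl)-3,4-dihydro-2H-chromen-3-yl]ethenyl}-4-hydroxy-2-(3-methylbut-2-en-1-yl)cyclobut-2-en-1-one (carbinol epimers) | COc1cc2c(c(OC)c1CC=C(C)C)C[C@H](/C=C/C1(O)C(OC(C)(C)C)=C(CC=C(C)C)C1=O)CO2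
F5 | step 15 | 2-tert-butoxy-5-[(3R)-5,7-dimethoxy-6-(3-methylbut-2-en-1-yl)-3,4-dihydro-2H-chromen-3-yl]-3-(3-methylbut-2-en-1-yl)benzene-1,4-diol | COc1cc2c(c(OC)c1CC=C(C)C)C[C@H](c1cc(O)c(OC(C)(C)C)c(CC=C(C)C)c1O)CO2
F6 | step 16 | 5-[(3R)-5,7-dimethoxy-6-(3-methylbut-2-en-1-yl)-3,4-dihydro-2H-chromen-3-yl]-3-(3-methylbut-2-en-1-yl)-2-(trimethylsilyloxy)cyclohexa-2,5-diene-1,4-dione | COc1cc2c(c(OC)c1CC=C(C)C)C[C@H](C1=CC(=O)C(O[Si](C)(C)C)=C(CC=C(C)C)C1=O)CO2
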